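I began with one turn of the catalyst.

substrate 0.20 M; reagent 0.600 equiv; free catalyst 2.5 mol%; impurity 1.3 mM

    substrate + free catalyst → catalyst intermediate A (k1 = 2.3 M⁻¹ s⁻¹)
    reagent + catalyst intermediate A → catalyst intermediate B (k2 = 190 M⁻¹ s⁻¹)
    catalyst intermediate B → by-product + catalyst intermediate C (k3 = 0.37 s⁻¹)
    catalyst intermediate C → catalyst intermediate D (k4 = 4.5 s⁻¹)
    catalyst intermediate D → free catalyst + target (k5 = 2.6 s⁻¹)
    free catalyst + impurity → spent catalyst (k6 = 2700 M⁻¹ s⁻¹)

- apparent order in free catalyst when 30 % of the substrate are converted (percent change of the rate of making target for one percent more free catalyst charged)
- apparent order in reagent when 30 % of the substrate are converted (percent change of the rate of making target for one percent more reagent charged)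

In this flask at 30 % conversion, [substrate] stood at 0.140 M and [reagent] at 0.0600 M, since the round uses the two one for one. A catalyst going round adds up its waits, so I wrote the rate of making target as [catalyst in the round] divided by the time of one round. At these concentrations I reckoned that time as 6.50 s. Reagent enters this sum at one step, where the wait 1/(k2[reagent]) was 0.0877 s, far shorter than the round. So these were the two times to compare. Dividing them gave 0.0135, and time dropped out: this is the share of one round spent waiting for reagent.

One percent more reagent charged, with the same amount used up, meant 2.00 percent more reagent left. I therefore multiplied the share by that and got an order of 0.0270. For the catalyst I looked at the numerator. Free catalyst met impurity faster than substrate, at 210 min⁻¹ against 28 min⁻¹ per free catalyst with each as charged, so I took the impurity's whole charge off the catalyst. That left 3.70 mM in the round and gave an order of 1.35.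

The forecast gave 1.35 for the order in free catalyst and 0.027 for the order in reagent, with “the reagent step only about 1.4% of the cycle time”, and my reckoning came to the same two figures.

The simulation gave 1.4 for the order in free catalyst and 0.027 for the order in reagent. At that conversion spent catalyst held 26.0 % of the catalyst, and my waiting share, taken of the part not spent, came to 0.999 % of the catalyst, beside the 0.994 % of the catalyst read as catalyst intermediate A, the form that waits for reagent. For the flask with twice the reagent charged, I took 0.180 M as left at the same conversion, and with the wait reckoned shorter in proportion the share gave a factor of 1.01 on the rate, where that run read 1.01.

The rate constants are those of an exercise.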